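Cuts: both O–benzyl bonds (C5-OH, C7-OH) go last. C5–O goes back to C5–Br, and O1–C8a of ring C back to an open 2-methoxy-1,3-diketone. C3–C4 of that diketone goes back to a ring-A aroyl chloride and a ring-B methoxymethyl ketone.
Enabling feature: C8a (bearing O1) and C5 (bearing OH) are the two ring-A carbons ortho to C4a, and both carry oxygen. C8-OMe and C6-OMe mirror each other across the C4a–C7 axis, so a 4-benzyloxy-2,6-dibromo-3,5-dimethoxybenzoyl group is symmetric and closure onto either bromine gives one chromenone.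
Forward: rings A and B come from bought arenes and are joined through C2–C3–C4 by enolate C-acylation. Ring C is then closed by copper-catalysed enolate O-arylation, and the remaining C5 bromide is exchanged for benzyloxy before one hydrogenolysis.
Stereochemistry: the target has no stereocentre. C3 of the diketone is racemic and enolisable and becomes sp2 on ring closure.

Key step: step 9

Remark: flavone atom numbers (O1, C2 to C8a) are also used for the corresponding atoms of the open-chain precursors.

Step 1
Reactants: 1 methyl 4-hydroxy-3,5-dimethoxybenzoate (methyl syringate)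
Product: 2 methyl 4-(benzyloxy)-3,5-dimethoxybenzoate
Conditions: BnBr (1.2 equiv), K2CO3 (2 equiv), DMF, 60 °C
Reagents that add atoms: benzyl bromide, BrCc1ccccc1
Why: Williamson ether synthesis on the acidic 4-OH of a syringate is routine under carbonate conditions, and benzyl is chosen because it withstands bromination, enolate and copper chemistry and leaves in the same final hydrogenolysis as the ether to be placed at C5.

Step 2
Reactants: 2 methyl 4-(benzyloxy)-3,5-dimethoxybenzoate
Product: 3 4-(benzyloxy)-3,5-dimethoxybenzoic acid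
Conditions: LiOH (3 equiv), THF/MeOH/H2O, 50 °C; then 1 M HCl
Reagents that add atoms: lithium hydroxide, [Li+].[OH-]
Why: Ordinary ester saponification by acyl–oxygen cleavage, placed before the bromination because the carbonyl is still unhindered here, whereas a 2,6-dibromobenzoate would resist hydroxide.

Step 3
Reactants: 3 4-(benzyloxy)-3,5-dimethoxybenzoic acid
Product: 4 4-(benzyloxy)-2,6-dibromo-3,5-dimethoxybenzoic acid
Conditions: NBS (2.4 equiv), DMF, rt → 50 °C, dark
Reagents that add atoms: N-bromosuccinimide, O=C1CCC(=O)N1Br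
Why: Twofold electrophilic aromatic bromination at the only free ring positions, each ortho to one methoxy group and para to the other, as is classical for gallic and 3,4,5-trialkoxybenzoic acids; NBS in the dark without added base avoids HBr (benzyl ether cleavage), benzylic radical bromination and ipso-bromodecarboxylation of a carboxylate, and the unactivated benzyl phenyl ring does not compete.

Step 4
Reactants: 4 4-(benzyloxy)-2,6-dibromo-3,5-dimethoxybenzoic acid
Product: 5 4-(benzyloxy)-2,6-dibromo-3,5-dimethoxybenzoyl chloride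
Conditions: (COCl)2 (1.5 equiv), DMF (cat.), CH2Cl2, 0 °C → rt; evaporated and used crude
Reagents that add atoms: oxalyl chloride, O=C(Cl)C(Cl)=O
Why: Acid chloride formation with oxalyl chloride under DMF catalysis (chloroiminium activation) works also for 2,6-disubstituted benzoic acids and leaves the aryl methyl ethers, the benzyl ether and the C–Br bonds untouched.

Step 5
Reactants: 6 1,2,4-trimethoxybenzene
Product: 7 1-bromo-2,4,5-trimethoxybenzene
Conditions: NBS (1.0 equiv), MeCN, 0 °C → rt
Reagents that add atoms: N-bromosuccinimide, O=C1CCC(=O)N1Br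
Why: Electrophilic aromatic bromination with NBS in MeCN goes to C5 of 6, the position para to the 2-methoxy and ortho to the 4-methoxy group, while C3 is buried between two methoxy groups and C6 is activated by only one.

Step 6
Reactants: 8 methoxyacetyl chloride
Product: 9 N,2-dimethoxy-N-methylacetamide
Conditions: MeNH(OMe)·HCl (1.1 equiv), Et3N (2.2 equiv), CH2Cl2, 0 °C → rt
Reagents that add atoms: N,O-dimethylhydroxylamine hydrochloride, CNOC.Cl
Why: N-acylation of the amine by the acid chloride gives the Weinreb amide, taken instead of a direct Friedel–Crafts acylation of 6 because strong Lewis acids decarbonylate methoxyacetyl chloride to a methoxymethyl cation and strip ortho methyl ethers.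

Step 7
Reactants: 7 1-bromo-2,4,5-trimethoxybenzene; 9 N,2-dimethoxy-N-methylacetamide
Product: 12 2-methoxy-1-(2,4,5-trimethoxyphenyl)ethan-1-one, via aryllithium 10 (not isolated), via tetrahedral lithium adduct 11 (not isolated)
Conditions: n-BuLi (1.05 equiv), THF, −78 °C; then 9 (1.1 equiv), −78 → 0 °C; 1 M HCl
Reagents that add atoms: none
Why: Bromine–lithium exchange followed by Weinreb ketone synthesis: 10 adds once to 9, chelated adduct 11 holds until the acidic quench so that no tertiary alcohol can form, and the bromine fixes the 2,4,5-pattern of ring B.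

Step 8
Reactants: 12 2-methoxy-1-(2,4,5-trimethoxyphenyl)ethan-1-one; 5 4-(benzyloxy)-2,6-dibromo-3,5-dimethoxybenzoyl chloride
Product: 15 1-[4-(benzyloxy)-2,6-dibromo-3,5-dimethoxyphenyl]-2-methoxy-3-(2,4,5-trimethoxyphenyl)propane-1,3-dione (racemic), via lithium enolate 13 (not isolated), via lithium diketonate 14 (not isolated)
Conditions: LiN(SiMe3)2 (2.2 equiv), THF, −78 °C; then 5 (1.0 equiv) in THF, −78 °C → rt; 1 M HCl
Reagents that add atoms: none
Why: Crossed Claisen-type C-acylation of a preformed lithium enolate by an aroyl chloride, the usual entry to 1-(2-haloaryl)-1,3-diketones; the second equivalent of base stores the more acidic product as chelated diketonate 14, which prevents proton exchange with 13 and a second acylation, and neither base nor enolate attacks the C–Br bonds.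

Step 9
Reactants: 15 1-[4-(benzyloxy)-2,6-dibromo-3,5-dimethoxyphenyl]-2-methoxy-3-(2,4,5-trimethoxyphenyl)propane-1,3-dione
Product: 17 7-(benzyloxy)-5-bromo-3,6,8-trimethoxy-2-(2,4,5-trimethoxyphenyl)-4H-chromen-4-one, via caesium enolate 16 (not isolated)
Conditions: CuI (20 mol %), 1,10-phenanthroline (40 mol %), Cs2CO3 (2 equiv), 4 Å MS, 1,4-dioxane, 100 °C, Ar
Reagents that add atoms: none
Why: Cs2CO3 turns 15 into enolate 16, whose oxygen on C2 (the carbon bearing ring B) binds phenanthroline-ligated monovalent copper; after rotation about C3–C4 the metal inserts into one ortho C–Br bond to give a trivalent copper aryl enolate, and reductive elimination forms O1–C8a and returns monovalent copper. The closest known reaction type is the intramolecular Ullmann O-arylation of 1-(2-haloaryl)-1,3-diketones, run with copper catalysis or with carbonate alone, which gives chromones and flavones. Ring C closes as a six-membered ring by attack of the enolate oxygen on an aromatic sp2 carbon whose departing C–Br bond lies outside the new ring (formally 6-exo), and the ortho C4 carbonyl both polarises that bond and holds the nucleophile within reach. No stereocentre is made, and the racemic C3 centre of 15 becomes sp2. The step needs O- over C-arylation, one bromine over the other, and a single substitution: C3 or the C4 oxygen could reach an ortho carbon only through a four-membered ring, the two bromines are exchanged by the mirror plane through C4a and C7 of ring A so that either closure gives 17, and the bromine left at C5 has no internal nucleophile.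

Step 10
Reactants: 17 7-(benzyloxy)-5-bromo-3,6,8-trimethoxy-2-(2,4,5-trimethoxyphenyl)-4H-chromen-4-one
Product: 18 5,7-bis(benzyloxy)-3,6,8-trimethoxy-2-(2,4,5-trimethoxyphenyl)-4H-chromen-4-one
Conditions: BnOH (3 equiv), CuI (20 mol %), 3,4,7,8-tetramethyl-1,10-phenanthroline (40 mol %), Cs2CO3 (2 equiv), toluene, 110 °C, Ar
Reagents that add atoms: benzyl alcohol, OCc1ccccc1
Why: Ullmann-type copper-catalysed C–O coupling of an aryl bromide with a primary alcohol, assisted by the peri C4 carbonyl that pre-coordinates copper next to C5–Br as in 1-haloanthraquinones and 2-halobenzoates, while carbonate in toluene keeps the alkoxide level low enough to spare the pyranone.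

Step 11
Reactants: 18 5,7-bis(benzyloxy)-3,6,8-trimethoxy-2-(2,4,5-trimethoxyphenyl)-4H-chromen-4-one
Product: 19 5,7-dihydroxy-3,6,8-trimethoxy-2-(2,4,5-trimethoxyphenyl)-4H-chromen-4-one (5,7-dihydroxy-3,6,8,2',4',5'-hexamethoxyflavone)
Conditions: H2 (1 atm), 10% Pd/C, EtOAc/MeOH, rt
Reagents that add atoms: none
Why: Catalytic hydrogenolysis of aryl benzyl ethers cleaves both benzylic C–O bonds at room temperature, whereas the six methyl ethers, the C4 carbonyl and the fully substituted C2=C3 bond are inert under one atmosphere of hydrogen.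

Compound list
1 | methyl 4-hydroxy-3,5-dimethoxybenzoate | COC(=O)c1cc(OC)c(O)c(OC)c1 | starting material
2 | methyl 4-(benzyloxy)-3,5-dimethoxybenzoate | COC(=O)c1cc(OC)c(OCc2ccccc2)c(OC)c1 | intermediate
3 | 4-(benzyloxy)-3,5-dimethoxybenzoic acid | OC(=O)c1cc(OC)c(OCc2ccccc2)c(OC)c1 | intermediate
4 | 4-(benzyloxy)-2,6-dibromo-3,5-dimethoxybenzoic acid | OC(=O)c1c(Br)c(OC)c(OCc2ccccc2)c(OC)c1Br | intermediate
5 | 4-(benzyloxy)-2,6-dibromo-3,5-dimethoxybenzoyl chloride | ClC(=O)c1c(Br)c(OC)c(OCc2ccccc2)c(OC)c1Br | intermediate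
6 | 1,2,4-trimethoxybenzene | COc1ccc(OC)c(OC)c1 | starting material
7 | 1-bromo-2,4,5-trimethoxybenzene | COc1cc(OC)c(Br)cc1OC | intermediate
8 | methoxyacetyl chloride | COCC(Cl)=O | starting material
9 | N,2-dimethoxy-N-methylacetamide | COCC(=O)N(C)OC | intermediate
10 | (2,4,5-trimethoxyphenyl)lithium (not isolated) | [Li]c1cc(OC)c(OC)cc1OC | intermediate
11 | lithium 2-methoxy-1-[methoxy(methyl)amino]-1-(2,4,5-trimethoxyphenyl)ethan-1-olate, racemic tetrahedral adduct (not isolated) | [Li]OC(COC)(N(C)OC)c1cc(OC)c(OC)cc1OC | intermediate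
12 | 2-methoxy-1-(2,4,5-trimethoxyphenyl)ethan-1-one | COCC(=O)c1cc(OC)c(OC)cc1OC | intermediate
13 | lithium (Z)-2-methoxy-1-(2,4,5-trimethoxyphenyl)ethen-1-olate, drawn as the chelated Z-enolate (not isolated) | [Li]O/C(=C\OC)c1cc(OC)c(OC)cc1OC | intermediate
14 | lithium (E)-3-[4-(benzyloxy)-2,6-dibromo-3,5-dimethoxyphenyl]-2-methoxy-3-oxo-1-(2,4,5-trimethoxyphenyl)prop-1-en-1-olate, enolate oxygen cis to the ring-A acyl carbon (not isolated) | [Li]O/C(c1cc(OC)c(OC)cc1OC)=C(/OC)C(=O)c1c(Br)c(OC)c(OCc2ccccc2)c(OC)c1Br | intermediate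
15 | 1-[4-(benzyloxy)-2,6-dibromo-3,5-dimethoxyphenyl]-2-methoxy-3-(2,4,5-trimethoxyphenyl)propane-1,3-dione, racemic | COc1cc(OC)c(C(=O)C(OC)C(=O)c2c(Br)c(OC)c(OCc3ccccc3)c(OC)c2Br)cc1OC | intermediate
16 | caesium (E)-3-[4-(benzyloxy)-2,6-dibromo-3,5-dimethoxyphenyl]-2-methoxy-3-oxo-1-(2,4,5-trimethoxyphenyl)prop-1-en-1-olate, enolate oxygen cis to the ring-A acyl carbon (not isolated) | [Cs+].[O-]/C(c1cc(OC)c(OC)cc1OC)=C(/OC)C(=O)c1c(Br)c(OC)c(OCc2ccccc2)c(OC)c1Br | intermediate
17 | 7-(benzyloxy)-5-bromo-3,6,8-trimethoxy-2-(2,4,5-trimethoxyphenyl)-4H-chromen-4-one | COc1cc(OC)c(-c2oc3c(OC)c(OCc4ccccc4)c(OC)c(Br)c3c(=O)c2OC)cc1OC | intermediate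
18 | 5,7-bis(benzyloxy)-3,6,8-trimethoxy-2-(2,4,5-trimethoxyphenyl)-4H-chromen-4-one | COc1cc(OC)c(-c2oc3c(OC)c(OCc4ccccc4)c(OC)c(OCc4ccccc4)c3c(=O)c2OC)cc1OC | intermediate
19 | 5,7-dihydroxy-3,6,8,2',4',5'-hexamethoxyflavone | COc1cc(OC)c(-c2oc3c(OC)c(O)c(OC)c(O)c3c(=O)c2OC)cc1OC | target

Total step count: 11. Longest linear sequence: 8 steps (1, 2, 3, 4, 8, 9, 10, 11, from 1).

Steps most likely to fail

Step 8 (C-acylation). The enolate may be acylated on oxygen rather than on carbon. Attack at a carbonyl screened by two ortho bromines may also be so slow that the silylamide base consumes the acid chloride. The fallback replaces acylation by aldol addition and oxidation; it sets out from 5 and returns at 15. Compound 5 is reduced with LiAlH(OtBu)3 in THF at −78 °C to 4-(benzyloxy)-2,6-dibromo-3,5-dimethoxybenzaldehyde F1. An aldehyde is less shielded and offers no O-acylation channel. Enolate 13, made from 12 with one equivalent of LiN(SiMe3)2, adds to F1 at −78 °C. After an NH4Cl quench this should give 3-[4-(benzyloxy)-2,6-dibromo-3,5-dimethoxyphenyl]-3-hydroxy-2-methoxy-1-(2,4,5-trimethoxyphenyl)propan-1-one F2 as a mixture of racemic diastereomers, which is of no consequence. Dess–Martin periodinane in CH2Cl2 then oxidises the carbinol to 15.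

Step 9 (ring closure). Copper may insert only slowly into a C–Br bond wedged between a methoxy group and the acyl group. That would leave time for retro-Claisen cleavage of the diketone and for reductive loss of bromine. The fallback changes the leaving group on ring A instead of forcing the conditions; it sets out from 3 and returns at 18.
- Acid 3 is diiodinated with NIS and catalytic CF3CO2H in MeCN to 4-(benzyloxy)-2,6-diiodo-3,5-dimethoxybenzoic acid F3.
- (COCl)2 and catalytic DMF convert it into 4-(benzyloxy)-2,6-diiodo-3,5-dimethoxybenzoyl chloride F4.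
- Acylation of enolate 13 in the manner of step 8 gives 1-[4-(benzyloxy)-2,6-diiodo-3,5-dimethoxyphenyl]-2-methoxy-3-(2,4,5-trimethoxyphenyl)propane-1,3-dione F5.
- The symmetry argument is unchanged. Aryl iodides enter Ullmann couplings at much lower temperature, so closure with CuI, 1,10-phenanthroline and Cs2CO3 can be run near 60 °C, where the diketone is safe. It should give 7-(benzyloxy)-5-iodo-3,6,8-trimethoxy-2-(2,4,5-trimethoxyphenyl)-4H-chromen-4-one F6.
- F6 takes the place of 17 in the benzyloxylation of step 10, for which an iodide is the classical partner, and gives 18.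

Step 10 (C5 benzyloxylation). Coupling may be slow at a bromide flanked by the C6 methoxy group and C4a. Competing processes are hydrodebromination at the expense of benzyl alcohol and opening of the pyranone by alkoxide attack at C2. The fallback replaces C–O coupling by borylation and oxidation; it sets out from 17 and returns at 19. Miyaura borylation of 17 (B2pin2, Pd2(dba)3, XPhos, KOAc, 1,4-dioxane, 100 °C) gives 7-(benzyloxy)-3,6,8-trimethoxy-5-(4,4,5,5-tetramethyl-1,3,2-dioxaborolan-2-yl)-2-(2,4,5-trimethoxyphenyl)-4H-chromen-4-one F7. Mild oxidation with NaBO3·4H2O in THF/H2O at rt gives 7-(benzyloxy)-5-hydroxy-3,6,8-trimethoxy-2-(2,4,5-trimethoxyphenyl)-4H-chromen-4-one F8, whose new phenol is hydrogen-bonded to the C4 carbonyl. Hydrogenolysis under the conditions of step 11 removes the single benzyl group and gives 19.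

Further compounds
F1 | step 8 | 4-(benzyloxy)-2,6-dibromo-3,5-dimethoxybenzaldehyde | O=Cc1c(Br)c(OC)c(OCc2ccccc2)c(OC)c1Br
F2 | step 8 | 3-[4-(benzyloxy)-2,6-dibromo-3,5-dimethoxyphenyl]-3-hydroxy-2-methoxy-1-(2,4,5-trimethoxyphenyl)propan-1-one, mixture of racemic diastereomers | COc1cc(OC)c(C(=O)C(OC)C(O)c2c(Br)c(OC)c(OCc3ccccc3)c(OC)c2Br)cc1OC
F3 | step 9 | 4-(benzyloxy)-2,6-diiodo-3,5-dimethoxybenzoic acid | OC(=O)c1c(I)c(OC)c(OCc2ccccc2)c(OC)c1I
F4 | step 9 | 4-(benzyloxy)-2,6-diiodo-3,5-dimethoxybenzoyl chloride | ClC(=O)c1c(I)c(OC)c(OCc2ccccc2)c(OC)c1I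
F5 | step 9 | 1-[4-(benzyloxy)-2,6-diiodo-3,5-dimethoxyphenyl]-2-methoxy-3-(2,4,5-trimethoxyphenyl)propane-1,3-dione, racemic | COc1cc(OC)c(C(=O)C(OC)C(=O)c2c(I)c(OC)c(OCc3ccccc3)c(OC)c2I)cc1OC
F6 | step 9 | 7-(benzyloxy)-5-iodo-3,6,8-trimethoxy-2-(2,4,5-trimethoxyphenyl)-4H-chromen-4-one | COc1cc(OC)c(-c2oc3c(OC)c(OCc4ccccc4)c(OC)c(I)c3c(=O)c2OC)cc1OC
F7 | step 10 | 7-(benzyloxy)-3,6,8-trimethoxy-5-(4,4,5,5-tetramethyl-1,3,2-dioxaborolan-2-yl)-2-(2,4,5-trimethoxyphenyl)-4H-chromen-4-one | COc1cc(OC)c(-c2oc3c(OC)c(OCc4ccccc4)c(OC)c(B4OC(C)(C)C(C)(C)O4)c3c(=O)c2OC)cc1OC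
F8 | step 10 | 7-(benzyloxy)-5-hydroxy-3,6,8-trimethoxy-2-(2,4,5-trimethoxyphenyl)-4H-chromen-4-one | COc1cc(OC)c(-c2oc3c(OC)c(OCc4ccccc4)c(OC)c(O)c3c(=O)c2OC)cc1OC
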